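**Retrosynthetic overview**

1. Target ⇒ (R)-shikonin 17 + 3-acetoxy-3-methylbutanoic acid 19. The side-chain ester is made last; the chelated peri-hydroxyls at C5/C8 should stay free.
2. 17 ⇒ 5,8-dimethoxy-1,4-naphthoquinone 12. The two methyl ethers of ring B are exchanged by reduction/acetylation, oxidation of ring B and saponification.
3. 12 ⇒ ring A (C1–C4, C4a, C8a) is built on preformed ring B in one three-component benzannulation: carbene complex 4 (C4 and C4a–C8a), CO (C1) and terminal alkyne 10 (C3–H, and C2 with the finished side chain). Bonds formed: C3–C4, C1–C2, C1–C8a.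
4. Enabling feature: ring A is para-dioxygenated (C1, C4) with C3 an unsubstituted CH, and ring B carries the same oxygen at C5 and C8. C1 and C4 are therefore equivalent once ring A is a quinone, so the direction of alkyne uptake cannot matter.
5. 10 ⇒ 3-(trimethylsilyl)propynal 5 by asymmetric allylboration (sets C1′) and cross-metathesis. Ring A is the only ring formed; ring B comes from 1.

Key step: step 6

Remark: in naphthazarins the 2-substituted and the 6-substituted 5,8-dihydroxy-1,4-naphthoquinone are rapidly interconverting tautomers, that is, one compound; the target SMILES shows one of them. C1′ is the side-chain carbinol carbon.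

**Step 1**
Reactants: 1 2-bromo-1,4-dimethoxybenzene
Product: 4 pentacarbonyl[(2,5-dimethoxyphenyl)(methoxy)methylidene]chromium, via aryllithium 2 (not isolated), via lithium acylchromate 3 (not isolated)
Conditions: n-BuLi, THF, −78 °C; Cr(CO)6, −78 °C → rt; then MeOTf, CH2Cl2, 0 °C → rt
Reagents that add atoms: hexacarbonylchromium, O=C=[Cr](=C=O)(=C=O)(=C=O)(=C=O)=C=O; methyl trifluoromethanesulfonate, COS(=O)(=O)C(F)(F)F
Why: Bromine–lithium exchange gives the aryllithium, which adds to a CO ligand of Cr(CO)6, and O-methylation of the acyl chromate gives the carbene complex of zerovalent chromium (Fischer carbene synthesis).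

**Step 2**
Reactants: 5 3-(trimethylsilyl)prop-2-ynal
Product: 7 (R)-1-(trimethylsilyl)hex-5-en-1-yn-3-ol, via borinate 6 (not isolated)
Conditions: (+)-Ipc2BOMe, allylMgBr, Et2O, 0 °C → rt; then 5, −78 °C; then NaOH, H2O2, 0 °C
Reagents that add atoms: allylmagnesium bromide, C=CC[Mg]Br
Why: Brown allylboration through a chair Zimmerman–Traxler transition state; the allylborane derived from (−)-α-pinene should deliver allyl to the Re face of the ynal and so set C1′ as (R), the alkynyl group outranking allyl.

**Step 3**
Reactants: 7 (R)-1-(trimethylsilyl)hex-5-en-1-yn-3-ol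
Product: 8 (R)-tert-butyldimethyl{[1-(trimethylsilyl)hex-5-en-1-yn-3-yl]oxy}silane
Conditions: TBSCl, imidazole, DMF, rt
Reagents that add atoms: tert-butyldimethylsilyl chloride, CC(C)(C)[Si](C)(C)Cl
Why: Standard O-silylation of a secondary alcohol; propargylic silyl ethers are well-tolerated alkyne partners in carbene benzannulations.

**Step 4**
Reactants: 8 (R)-tert-butyldimethyl{[1-(trimethylsilyl)hex-5-en-1-yn-3-yl]oxy}silane
Product: 9 (R)-tert-butyldimethyl{[6-methyl-1-(trimethylsilyl)hept-5-en-1-yn-3-yl]oxy}silane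
Conditions: 2-methyl-2-butene (excess), second-generation Grubbs catalyst RuCl2(=CHPh)(H2IMes)(PCy3) (cat.), CH2Cl2, 40 °C
Reagents that add atoms: 2-methyl-2-butene, CC=C(C)C
Why: Olefin cross-metathesis of a terminal alkene with 2-methyl-2-butene installs the dimethylvinyl terminus with loss of propene, while the C-silyl group keeps the alkyne out of enyne metathesis.

**Step 5**
Reactants: 9 (R)-tert-butyldimethyl{[6-methyl-1-(trimethylsilyl)hept-5-en-1-yn-3-yl]oxy}silane
Product: 10 (R)-tert-butyldimethyl[(6-methylhept-5-en-1-yn-3-yl)oxy]silane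
Conditions: K2CO3 (cat.), MeOH, rt
Reagents that add atoms: none
Why: Methanolysis cleaves the alkynyl C–Si bond selectively; the O-silyl ether is stable to these conditions.

**Step 6**
Reactants: 4 pentacarbonyl[(2,5-dimethoxyphenyl)(methoxy)methylidene]chromium; 10 (R)-tert-butyldimethyl[(6-methylhept-5-en-1-yn-3-yl)oxy]silane
Product: 12 2-[(R)-1-(tert-butyldimethylsilyloxy)-4-methylpent-3-en-1-yl]-5,8-dimethoxynaphthalene-1,4-dione, via naphthol chromium tricarbonyl complex 11 (not isolated)
Conditions: THF (degassed), 55 °C; then (NH4)2Ce(NO3)6, MeCN/H2O, 0 °C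
Reagents that add atoms: water, O
Why: Thermal loss of one CO from 4 lets the terminal alkyne insert into the Cr=C bond, which joins the alkyne CH (C3) to the carbene carbon (C4); CO insertion into the resulting vinylcarbene then gives a chromium-bound dienylketene (C1–C2 bond), and a 6π-electrocyclisation onto the free ortho carbon of the aryl group (C1–C8a bond) followed by enolisation closes ring A as the Cr(CO)3-bound 4-methoxy-1-naphthol 11. The closest known reaction type is the Dötz benzannulation of aryl(methoxy)carbene pentacarbonylchromium complexes with terminal alkynes with an oxidative work-up by tetravalent cerium, which removes the metal and turns the 4-methoxy-1-naphthol into the 1,4-quinone (the C4 oxygen then comes from water and the methoxy group leaves as methanol). Ring A is the only ring closed, by 6π-electrocyclisation of the metal-bound ketene to a six-membered carbocycle. No stereocentre is formed: C1′ is a spectator, since its C–H is not acidic and no bond to it is broken, and the planar chirality of 11 disappears with the metal. The step needs CO insertion to win over indene and furan formation, which an aryl methoxy carbene, THF and a terminal alkyne should favour. It needs no regiocontrol: the branched substituent should end up next to the CO-derived C1, but because ring B carries the same methoxy group at C5 and C8 and both C1 and C4 become carbonyls, either mode of alkyne uptake gives the same quinone 12.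

**Step 7**
Reactants: 12 2-[(R)-1-(tert-butyldimethylsilyloxy)-4-methylpent-3-en-1-yl]-5,8-dimethoxynaphthalene-1,4-dione
Product: 13 2-[(R)-1-hydroxy-4-methylpent-3-en-1-yl]-5,8-dimethoxynaphthalene-1,4-dione
Conditions: HF·pyridine, THF, 0 °C → rt
Reagents that add atoms: none
Why: Fluoride-driven desilylation under weakly acidic conditions that a quinone tolerates; C1′ sits on an electron-poor quinone ring and cannot ionise, so the configuration should be kept.

**Step 8**
Reactants: 13 2-[(R)-1-hydroxy-4-methylpent-3-en-1-yl]-5,8-dimethoxynaphthalene-1,4-dione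
Product: 15 (R)-1-(1,4-diacetoxy-5,8-dimethoxynaphthalen-2-yl)-4-methylpent-3-en-1-yl acetate, via hydroquinone 14 (not isolated)
Conditions: Zn dust, Ac2O, pyridine, CH2Cl2, 0 °C → rt; then DMAP (cat.)
Reagents that add atoms: acetic anhydride, CC(=O)OC(C)=O
Why: Reductive acetylation: zinc reduces the quinone and the phenolates are trapped at once as aryl acetates, and DMAP is added only afterwards to acetylate the slower side-chain alcohol, so that no free ortho-phenol is ever present next to a benzylic leaving group.

**Step 9**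
Reactants: 15 (R)-1-(1,4-diacetoxy-5,8-dimethoxynaphthalen-2-yl)-4-methylpent-3-en-1-yl acetate
Product: 16 (R)-1-(1,4-diacetoxy-5,8-dioxo-5,8-dihydronaphthalen-2-yl)-4-methylpent-3-en-1-yl acetate
Conditions: (NH4)2Ce(NO3)6, MeCN/H2O, 0 °C
Reagents that add atoms: water, O
Why: Oxidative demethylation of a para-dimethoxyarene by tetravalent cerium; it should take place in ring B only, because the two acetoxy groups make ring A too electron-poor to be oxidised.

**Step 10**
Reactants: 16 (R)-1-(1,4-diacetoxy-5,8-dioxo-5,8-dihydronaphthalen-2-yl)-4-methylpent-3-en-1-yl acetate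
Product: 17 (R)-5,8-dihydroxy-2-(1-hydroxy-4-methylpent-3-en-1-yl)naphthalene-1,4-dione ((R)-shikonin)
Conditions: NaOH (1 M aq.), MeOH, N2, 0 °C; then HCl (1 M aq.)
Reagents that add atoms: none
Why: Saponification of the two aryl acetates and the side-chain acetate by acyl–oxygen cleavage, which leaves C1′ untouched; the 6-substituted naphthazarin set free is the tautomer of 17 and equilibrates to it.

**Step 11**
Reactants: 18 3-hydroxy-3-methylbutanoic acid
Product: 19 3-acetoxy-3-methylbutanoic acid
Conditions: AcCl (neat), rt; then H2O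
Reagents that add atoms: acetyl chloride, CC(=O)Cl
Why: O-acetylation of the tertiary alcohol by neat acetyl chloride without base, which avoids base-induced elimination; the aqueous work-up returns the free carboxylic acid.

**Step 12**
Reactants: 17 (R)-shikonin; 19 3-acetoxy-3-methylbutanoic acid
Product: 21 (R)-1-(5,8-dihydroxy-1,4-dioxo-1,4-dihydronaphthalen-2-yl)-4-methylpent-3-en-1-yl 3-acetoxy-3-methylbutanoate, via O-acylisourea 20 (not isolated)
Conditions: DCC, DMAP (cat.), CH2Cl2, 0 °C → rt
Reagents that add atoms: none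
Why: Steglich esterification; the two peri-hydroxyls are held in hydrogen bonds to the quinone carbonyls and are poor nucleophiles, so the secondary side-chain alcohol should be acylated selectively, with retention at C1′ because only an acyl–oxygen bond is formed.

**Compound list**

1 | 2-bromo-1,4-dimethoxybenzene | COc1ccc(OC)c(Br)c1 | starting material
2 | (2,5-dimethoxyphenyl)lithium | [Li]c1cc(OC)ccc1OC | intermediate
3 | lithium pentacarbonyl[(2,5-dimethoxyphenyl)(oxido)methylidene]chromate | [Li+].[O-]C(c1cc(OC)ccc1OC)=[Cr](=C=O)(=C=O)(=C=O)(=C=O)=C=O | intermediate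
4 | pentacarbonyl[(2,5-dimethoxyphenyl)(methoxy)methylidene]chromium | COC(c1cc(OC)ccc1OC)=[Cr](=C=O)(=C=O)(=C=O)(=C=O)=C=O | intermediate
5 | 3-(trimethylsilyl)prop-2-ynal | C[Si](C)(C)C#CC=O | starting material
6 | (R)-1-(trimethylsilyl)hex-5-en-1-yn-3-yl diisopinocampheylborinate | B(O[C@H](CC=C)C#C[Si](C)(C)C)([C@H]1C[C@H]2C[C@@H]([C@@H]1C)C2(C)C)[C@H]1C[C@H]2C[C@@H]([C@@H]1C)C2(C)C | intermediate
7 | (R)-1-(trimethylsilyl)hex-5-en-1-yn-3-ol | O[C@H](CC=C)C#C[Si](C)(C)C | intermediate
8 | (R)-tert-butyldimethyl{[1-(trimethylsilyl)hex-5-en-1-yn-3-yl]oxy}silane | CC(C)(C)[Si](C)(C)O[C@H](CC=C)C#C[Si](C)(C)C | intermediate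
9 | (R)-tert-butyldimethyl{[6-methyl-1-(trimethylsilyl)hept-5-en-1-yn-3-yl]oxy}silane | CC(C)(C)[Si](C)(C)O[C@H](CC=C(C)C)C#C[Si](C)(C)C | intermediate
10 | (R)-tert-butyldimethyl[(6-methylhept-5-en-1-yn-3-yl)oxy]silane | CC(C)(C)[Si](C)(C)O[C@H](CC=C(C)C)C#C | intermediate
11 | tricarbonyl{η6-2-[(R)-1-(tert-butyldimethylsilyloxy)-4-methylpent-3-en-1-yl]-4,5,8-trimethoxynaphthalen-1-ol}chromium (SMILES gives the ligand and the Cr(CO)3 unit as two parts) | CC(C)(C)[Si](C)(C)O[C@H](CC=C(C)C)c1cc(OC)c2c(OC)ccc(OC)c2c1O.O=C=[Cr](=C=O)=C=O | intermediate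
12 | 2-[(R)-1-(tert-butyldimethylsilyloxy)-4-methylpent-3-en-1-yl]-5,8-dimethoxynaphthalene-1,4-dione | CC(C)(C)[Si](C)(C)O[C@H](CC=C(C)C)C1=CC(=O)c2c(OC)ccc(OC)c2C1=O | intermediate
13 | 2-[(R)-1-hydroxy-4-methylpent-3-en-1-yl]-5,8-dimethoxynaphthalene-1,4-dione | O[C@H](CC=C(C)C)C1=CC(=O)c2c(OC)ccc(OC)c2C1=O | intermediate
14 | 2-[(R)-1-hydroxy-4-methylpent-3-en-1-yl]-5,8-dimethoxynaphthalene-1,4-diol (present as its zinc phenolate) | O[C@H](CC=C(C)C)c1cc(O)c2c(OC)ccc(OC)c2c1O | intermediate
15 | (R)-1-(1,4-diacetoxy-5,8-dimethoxynaphthalen-2-yl)-4-methylpent-3-en-1-yl acetate | CC(=O)O[C@H](CC=C(C)C)c1cc(OC(C)=O)c2c(OC)ccc(OC)c2c1OC(C)=O | intermediate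
16 | (R)-1-(1,4-diacetoxy-5,8-dioxo-5,8-dihydronaphthalen-2-yl)-4-methylpent-3-en-1-yl acetate (5,8-diacetoxy-6-substituted 1,4-naphthoquinone) | CC(=O)O[C@H](CC=C(C)C)c1cc(OC(C)=O)c2C(=O)C=CC(=O)c2c1OC(C)=O | intermediate
17 | (R)-5,8-dihydroxy-2-(1-hydroxy-4-methylpent-3-en-1-yl)naphthalene-1,4-dione ((R)-shikonin) | O[C@H](CC=C(C)C)C1=CC(=O)c2c(O)ccc(O)c2C1=O | intermediate
18 | 3-hydroxy-3-methylbutanoic acid | CC(C)(O)CC(=O)O | starting material
19 | 3-acetoxy-3-methylbutanoic acid | CC(=O)OC(C)(C)CC(=O)O | intermediate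
20 | O-(3-acetoxy-3-methylbutanoyl)-N,N′-dicyclohexylisourea | CC(=O)OC(C)(C)CC(=O)OC(=NC1CCCCC1)NC1CCCCC1 | intermediate
21 | (R)-1-(5,8-dihydroxy-1,4-dioxo-1,4-dihydronaphthalen-2-yl)-4-methylpent-3-en-1-yl 3-acetoxy-3-methylbutanoate | CC(=O)OC(C)(C)CC(=O)O[C@H](CC=C(C)C)C1=CC(=O)c2c(O)ccc(O)c2C1=O | target

**Step count and risks**

Total step count: 12. Longest linear sequence: 10 steps (steps 2–10 and 12).

Steps most likely to fail:

1. Step 6. What may go wrong: CO insertion may be incomplete, so that the vinylcarbene closes without CO to indene or furan products; the alkyne may oligomerise; CO loss from the ortho-methoxy-chelated carbene may be slow. The fallback replaces the carbene benzannulation by a phthaloylcobalt–alkyne annulation; it sets out from 1 and 10 and comes back at 12. Compound 1 with NaNH2 and 1,1-dimethoxyethene (THF, reflux) would give 3,6-dimethoxybenzyne F1 and, by [2+2] cycloaddition, the acetal 2,5,7,7-tetramethoxybicyclo[4.2.0]octa-1,3,5-triene F2. Aqueous HCl would hydrolyse this to 3,6-dimethoxybenzocyclobutenone F3. NBS (2 equiv., CCl4, reflux) would give the 8,8-dibromide F4, and aqueous H2SO4 the dione 3,6-dimethoxybenzocyclobutene-1,2-dione F5. ClCo(PPh3)3 would add oxidatively across the C(O)–C(O) bond to give the phthaloylcobalt complex F6, a complex of trivalent cobalt. Alkyne 10 with AgBF4 in MeCN would then insert and, after reductive elimination, give 12. The symmetry of F1 and F5 again removes every regiochemical question.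

2. Step 12. What may go wrong: the DMAP-activated β-acetoxy acyl donor may lose acetic acid and deliver the 3-methylbut-2-enoate; the phenols may be over-acylated; the O-acylisourea may rearrange to the N-acylurea. The fallback never activates the β-acetoxy acid; it sets out from 17 and 18 and comes back at 21. DCC/DMAP coupling of 17 with the hydroxy acid 18, through the O-acylisourea F7, would give the β-hydroxy ester F8. Exhaustive acetylation (Ac2O, DMAP, Et3N, CH2Cl2) would give the triacetate F9. NH4OAc in aqueous MeOH would then cleave only the two aryl acetates, and any aryl ester formed by over-acylation, to give 21.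

3. Step 2. What may go wrong: facial selectivity of the allylboration may be insufficient with the small, linear ynal, and the C-silyl group may be partly lost in the basic oxidative work-up. The fallback sets the stereocentre by reduction instead; it sets out from 5 and comes back at 7. AllylMgBr (THF, −78 °C, aqueous quench) would give the racemic alcohol F10, and Dess–Martin periodinane the ynone F11. Asymmetric transfer hydrogenation with RuCl[(R,R)-TsDPEN](p-cymene) in i-PrOH should give 7, the alkynyl group taking the place an aryl group takes in this reduction; the sense of induction would be confirmed on 7 before it is carried on.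

**Further compounds**

F1 | step 6 | 3,6-dimethoxybenzyne | COC1=CC=C(OC)C#C1
F2 | step 6 | 2,5,7,7-tetramethoxybicyclo[4.2.0]octa-1,3,5-triene | COc1ccc(OC)c2c1CC2(OC)OC
F3 | step 6 | 2,5-dimethoxybicyclo[4.2.0]octa-1,3,5-trien-7-one | COc1ccc(OC)c2c1CC2=O
F4 | step 6 | 8,8-dibromo-2,5-dimethoxybicyclo[4.2.0]octa-1,3,5-trien-7-one | COc1ccc(OC)c2c1C(Br)(Br)C2=O
F5 | step 6 | 2,5-dimethoxybicyclo[4.2.0]octa-1,3,5-triene-7,8-dione | COc1ccc(OC)c2c1C(=O)C2=O
F6 | step 6 | chloro(3,6-dimethoxyphthaloyl)bis(triphenylphosphine)cobalt | COc1ccc(OC)c2c1C(=O)[Co-2](Cl)([P+](c3ccccc3)(c3ccccc3)c3ccccc3)([P+](c3ccccc3)(c3ccccc3)c3ccccc3)C2=O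
F7 | step 12 | O-(3-hydroxy-3-methylbutanoyl)-N,N′-dicyclohexylisourea | CC(C)(O)CC(=O)OC(=NC1CCCCC1)NC1CCCCC1
F8 | step 12 | (R)-1-(5,8-dihydroxy-1,4-dioxo-1,4-dihydronaphthalen-2-yl)-4-methylpent-3-en-1-yl 3-hydroxy-3-methylbutanoate | CC(C)(O)CC(=O)O[C@H](CC=C(C)C)C1=CC(=O)c2c(O)ccc(O)c2C1=O
F9 | step 12 | (R)-1-(5,8-diacetoxy-1,4-dioxo-1,4-dihydronaphthalen-2-yl)-4-methylpent-3-en-1-yl 3-acetoxy-3-methylbutanoate | CC(=O)OC(C)(C)CC(=O)O[C@H](CC=C(C)C)C1=CC(=O)c2c(OC(C)=O)ccc(OC(C)=O)c2C1=O
F10 | step 2 | racemic 1-(trimethylsilyl)hex-5-en-1-yn-3-ol | OC(CC=C)C#C[Si](C)(C)C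
F11 | step 2 | 1-(trimethylsilyl)hex-5-en-1-yn-3-one | C=CCC(=O)C#C[Si](C)(C)C
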